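## Retrosynthetic overview

1. The (Z)-4-oxodec-2-enoate is cut at its C=C bond: a Z-selective Ando olefination of the C7 (diphenoxyphosphoryl)acetate with 2-oxooctanal is the last step; the C3 acetate goes on just before.
2. Both rings are opened at C–O bonds. The key step is the 6-endo attack of the C8 hydroxyl on C4 of a 4,5-epoxide (inversion at C4), which closes ring A (tetrahydropyran); the freed C5–OH then acylates itself on the C1 imide and closes ring B (δ-lactone) in the same flask.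
3. The epoxide comes from C3–OH-directed epoxidation of an E-trisubstituted alkene; the C2–C3 bond comes from a magnesium-catalysed Evans anti-aldol on a C3 enal.
4. The enal comes from cross-metathesis with methacrolein of the Z-crotylboration product of (S)-lactaldehyde triethylsilyl ether (from ethyl (S)-lactate).

Assumption: locants C1–C9 in the text follow the carbon chain of the core (C1 lactone carbonyl, C9 the methyl on the pyran carbon next to the ring oxygen), and (Z)-crotylboronic acid pinacol ester and (diphenoxyphosphoryl)acetic acid are bought.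

## Route

Step 1
Reactants: 1 ethyl (S)-2-hydroxypropanoate (ethyl L-lactate)
Product: 2 ethyl (S)-2-[(triethylsilyl)oxy]propanoate
Conditions: Et3SiCl, imidazole, DMF, 0 → 23 °C
Reagents that add atoms: chlorotriethylsilane, CC[Si](Cl)(CC)CC
Why: Imidazole-promoted silylation of a secondary alcohol; the C8 stereocentre comes from the chiral pool and is not touched, and the triethylsilyl group is chosen because it can later be removed beside a tert-butyldimethylsilyl ether.

Step 2
Reactants: 2 ethyl (S)-2-[(triethylsilyl)oxy]propanoate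
Product: 3 (S)-2-[(triethylsilyl)oxy]propanal
Conditions: i-Bu2AlH (1.05 equiv), CH2Cl2, −78 °C; aq. sodium potassium tartrate
Reagents that add atoms: none
Why: Partial ester reduction with i-Bu2AlH stops at the aluminium hemiacetal at −78 °C and gives the aldehyde on work-up without epimerising the α-silyloxy centre.

Step 3
Reactants: 3 (S)-2-[(triethylsilyl)oxy]propanal; 4 (Z)-crotylboronic acid pinacol ester
Product: 5 (2S,3R,4S)-4-methyl-2-[(triethylsilyl)oxy]hex-5-en-3-ol
Conditions: toluene, 4 Å MS, 23 °C, 48 h; aq. NaHCO3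
Reagents that add atoms: none
Why: Crotylboration through a closed chair (Zimmerman–Traxler) transition state: the Z-crotyl geometry sets C6-Me/C7-OH syn, and polar Felkin–Anh (Cornforth) approach anti to the α-silyloxy group sets C7-OH/C8-O anti, a preference that is particularly strong for Z-crotylboronates.

Step 4
Reactants: 5 (2S,3R,4S)-4-methyl-2-[(triethylsilyl)oxy]hex-5-en-3-ol
Product: 6 tert-butyldimethyl{[(2S,3R,4S)-4-methyl-2-[(triethylsilyl)oxy]hex-5-en-3-yl]oxy}silane
Conditions: t-BuMe2SiOTf, 2,6-lutidine, CH2Cl2, −78 → 0 °C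
Reagents that add atoms: tert-butyldimethylsilyl trifluoromethanesulfonate, CC(C)(C)[Si](C)(C)OS(=O)(=O)C(F)(F)F
Why: Silyl triflate silylation of the hindered C7 hydroxyl; this ether keeps O7 out of the later epoxide chemistry and tells C7–OH apart from C3–OH at the end.

Step 5
Reactants: 6 tert-butyldimethyl{[(2S,3R,4S)-4-methyl-2-[(triethylsilyl)oxy]hex-5-en-3-yl]oxy}silane; 7 methacrolein (2-methylprop-2-enal)
Product: 8 (2E,4S,5R,6S)-5-[(tert-butyldimethylsilyl)oxy]-2,4-dimethyl-6-[(triethylsilyl)oxy]hept-2-enal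
Conditions: 7 (8 equiv), [1,3-bis(2,4,6-trimethylphenyl)imidazolidin-2-ylidene]dichloro(2-isopropoxybenzylidene)ruthenium (second-generation Hoveyda–Grubbs catalyst, 5 mol%), CH2Cl2, 40 °C
Reagents that add atoms: none
Why: Olefin cross-metathesis of a terminal alkene with an excess of a 1,1-disubstituted electron-poor partner gives the trisubstituted enal as the E isomer under thermodynamic control, with ethene lost and no stereocentre touched.

Step 6
Reactants: 8 (2E,4S,5R,6S)-5-[(tert-butyldimethylsilyl)oxy]-2,4-dimethyl-6-[(triethylsilyl)oxy]hept-2-enal; 9 (S)-4-benzyl-3-propanoyl-1,3-oxazolidin-2-one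
Product: 11 (S)-4-benzyl-3-[(2R,3S,4E,6S,7R,8S)-7-[(tert-butyldimethylsilyl)oxy]-3,8-dihydroxy-2,4,6-trimethylnon-4-enoyl]-1,3-oxazolidin-2-one, via silylated aldol adduct 10 (not isolated)
Conditions: MgCl2 (0.2 equiv), Et3N, Me3SiCl, EtOAc, 23 °C; then PPTS, MeOH, 23 °C
Reagents that add atoms: chlorotrimethylsilane, C[Si](C)(C)Cl (its silyl group is carried by intermediate 10 only)
Why: Evans magnesium-halide-catalysed direct anti-aldol: the chelated Z-enolate of the imide adds to the α-unbranched-free (non-α-enolisable) enal on the face away from the benzyl group through a boat transition state, giving the (2R,3S) anti pair, Me3SiCl turns the magnesium aldolate over, and PPTS in methanol then removes the trimethylsilyl and triethylsilyl ethers while the tert-butyldimethylsilyl ether stays.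

Step 7
Reactants: 11 (S)-4-benzyl-3-[(2R,3S,4E,6S,7R,8S)-7-[(tert-butyldimethylsilyl)oxy]-3,8-dihydroxy-2,4,6-trimethylnon-4-enoyl]-1,3-oxazolidin-2-one
Product: 12 (S)-4-benzyl-3-[(2R,3S,4S,5S,6S,7R,8S)-7-[(tert-butyldimethylsilyl)oxy]-4,5-epoxy-3,8-dihydroxy-2,4,6-trimethylnonanoyl]-1,3-oxazolidin-2-one
Conditions: VO(acac)2 (5 mol%), t-BuOOH (1.5 equiv), 2,6-lutidine (0.3 equiv), CH2Cl2, 0 °C
Reagents that add atoms: tert-butyl hydroperoxide, CC(C)(C)OO
Why: Hydroxyl-directed vanadium-catalysed epoxidation (Sharpless–Michaelson type): the allylic C3–OH delivers the oxygen to the alkene face that avoids A1,2 strain between C2 and the C4 methyl, giving the erythro (anti) epoxy alcohol and so the (4S,5S) epoxide, and the lutidine buffer keeps the epoxide from opening early.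

Step 8
Reactants: 12 (S)-4-benzyl-3-[(2R,3S,4S,5S,6S,7R,8S)-7-[(tert-butyldimethylsilyl)oxy]-4,5-epoxy-3,8-dihydroxy-2,4,6-trimethylnonanoyl]-1,3-oxazolidin-2-one
Product: 14 (3R,4S,4aR,6S,7R,8S,8aS)-7-[(tert-butyldimethylsilyl)oxy]-4-hydroxy-3,4a,6,8-tetramethylhexahydropyrano[3,2-b]pyran-2(3H)-one, via hydroxy oxane imide 13 (not isolated)
Conditions: (R)-3,3′-bis(2,4,6-triisopropylphenyl)-1,1′-binaphthyl-2,2′-diyl hydrogen phosphate ((R)-TRIP, 10 mol%), 4 Å MS, toluene, −20 → 23 °C; then Et3N (2 equiv), 23 °C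
Reagents that add atoms: none
Why: Proposed new method: a confined chiral phosphoric acid acts as a bifunctional proton shuttle (P–OH to the epoxide oxygen, P=O accepting the C8–OH proton), so that the epoxide opens in a concerted SN2-like attack of O8 at the fully substituted C4 through a chair in which C6-Me, C7-OSi and C8-Me are all equatorial, with inversion at C4, retention at C5 and no free cation (hence no semipinacol shift), while the catalyst pocket and a hydrogen bond from the free C3–OH to the phosphate are meant to disfavour the competing 5-exo attack at C5; the released C5–OH then attacks the imide carbonyl through a six-membered transition state (Et3N) to close the lactone and expel the oxazolidinone; the closest known reaction type is the phosphoric-acid-catalysed, catalyst-controlled 6-endo (anti-Baldwin) cyclisation of 4,5-epoxy alcohols with disubstituted epoxides, which has not been shown for a trisubstituted epoxide whose attacked carbon is quaternary and flanked by a hydroxyl-bearing carbon, nor in tandem with a lactonisation.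

Step 9
Reactants: 14 (3R,4S,4aR,6S,7R,8S,8aS)-7-[(tert-butyldimethylsilyl)oxy]-4-hydroxy-3,4a,6,8-tetramethylhexahydropyrano[3,2-b]pyran-2(3H)-one
Product: 15 (3R,4S,4aS,6S,7R,8S,8aS)-7-[(tert-butyldimethylsilyl)oxy]-3,4a,6,8-tetramethyl-2-oxooctahydropyrano[3,2-b]pyran-4-yl acetate
Conditions: Ac2O, pyridine, DMAP (cat.), CH2Cl2, 0 → 23 °C
Reagents that add atoms: acetic anhydride, CC(=O)OC(C)=O
Why: DMAP-catalysed acylation of the only free hydroxyl (C3–OH); the mild base at low temperature does not epimerise C2 or eliminate the β-acetoxy lactone.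

Step 10
Reactants: 15 (3R,4S,4aS,6S,7R,8S,8aS)-7-[(tert-butyldimethylsilyl)oxy]-3,4a,6,8-tetramethyl-2-oxooctahydropyrano[3,2-b]pyran-4-yl acetate
Product: 16 (3R,4S,4aS,6S,7R,8R,8aS)-7-hydroxy-3,4a,6,8-tetramethyl-2-oxooctahydropyrano[3,2-b]pyran-4-yl acetate
Conditions: 48% aq. HF, MeCN, 0 → 23 °C
Reagents that add atoms: none
Why: Acidic fluoride desilylation of the hindered secondary silyl ether; lactone and acetate are stable to these non-basic conditions.

Step 11
Reactants: 16 (3R,4S,4aS,6S,7R,8R,8aS)-7-hydroxy-3,4a,6,8-tetramethyl-2-oxooctahydropyrano[3,2-b]pyran-4-yl acetate; 17 (diphenoxyphosphoryl)acetic acid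
Product: 18 (3R,4S,4aS,6S,7R,8R,8aS)-4-acetoxy-3,4a,6,8-tetramethyl-2-oxooctahydropyrano[3,2-b]pyran-7-yl (diphenoxyphosphoryl)acetate
Conditions: DCC, DMAP (cat.), CH2Cl2, 0 → 23 °C
Reagents that add atoms: none
Why: Steglich esterification; the phosphonoacetic acid is a highly reactive acyl donor for the hindered C7–OH, and C7 keeps its configuration because its C–O bond is not broken.

Step 12
Reactants: 19 octane-1,2-diol (racemic)
Product: 20 2-oxooctanal
Conditions: (COCl)2, DMSO, CH2Cl2, −78 °C; Et3N, −78 → 0 °C; non-aqueous work-up, short-path distillation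
Reagents that add atoms: none
Why: Swern oxidation of both hydroxyls of a 1,2-diol gives the α-keto aldehyde without C–C cleavage; no stereocentre is involved.

Step 13
Reactants: 18 (3R,4S,4aS,6S,7R,8R,8aS)-4-acetoxy-3,4a,6,8-tetramethyl-2-oxooctahydropyrano[3,2-b]pyran-7-yl (diphenoxyphosphoryl)acetate; 20 2-oxooctanal
Product: 21 botcinin J, (3R,4S,4aS,6S,7R,8R,8aS)-4-acetoxy-3,4a,6,8-tetramethyl-2-oxooctahydropyrano[3,2-b]pyran-7-yl (2Z)-4-oxodec-2-enoate
Conditions: NaN(SiMe3)2 (1.0 equiv), THF, −78 °C; then 20 (1.5 equiv), −78 °C; AcOH quench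
Reagents that add atoms: none
Why: Ando-type Z-selective Horner–Wadsworth–Emmons olefination: the electron-poor diaryl phosphonate makes collapse of the kinetic adduct fast and irreversible, which gives the Z-alkene; one equivalent of base deprotonates only the phosphonate (far more acidic than the lactone or acetate α-hydrogens), and the aldehyde carbonyl of 20 reacts much faster than its ketone.

## Compound list

1 | ethyl (S)-2-hydroxypropanoate | C[C@H](O)C(=O)OCC | starting material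
2 | ethyl (S)-2-[(triethylsilyl)oxy]propanoate | C[C@H](O[Si](CC)(CC)CC)C(=O)OCC | intermediate
3 | (S)-2-[(triethylsilyl)oxy]propanal | C[C@H](O[Si](CC)(CC)CC)C=O | intermediate
4 | (Z)-crotylboronic acid pinacol ester, 2-[(2Z)-but-2-en-1-yl]-4,4,5,5-tetramethyl-1,3,2-dioxaborolane | C/C=C\CB1OC(C)(C)C(C)(C)O1 | starting material
5 | (2S,3R,4S)-4-methyl-2-[(triethylsilyl)oxy]hex-5-en-3-ol | C[C@H](O[Si](CC)(CC)CC)[C@H](O)[C@@H](C)C=C | intermediate
6 | tert-butyldimethyl{[(2S,3R,4S)-4-methyl-2-[(triethylsilyl)oxy]hex-5-en-3-yl]oxy}silane | C[C@H](O[Si](CC)(CC)CC)[C@H](O[Si](C)(C)C(C)(C)C)[C@@H](C)C=C | intermediate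
7 | methacrolein (2-methylprop-2-enal) | CC(=C)C=O | starting material
8 | (2E,4S,5R,6S)-5-[(tert-butyldimethylsilyl)oxy]-2,4-dimethyl-6-[(triethylsilyl)oxy]hept-2-enal | C[C@H](O[Si](CC)(CC)CC)[C@H](O[Si](C)(C)C(C)(C)C)[C@@H](C)/C=C(\C)C=O | intermediate
9 | (S)-4-benzyl-3-propanoyl-1,3-oxazolidin-2-one | CCC(=O)N1[C@@H](Cc2ccccc2)COC1=O | starting material
10 | (S)-4-benzyl-3-[(2R,3S,4E,6S,7R,8S)-7-[(tert-butyldimethylsilyl)oxy]-2,4,6-trimethyl-8-[(triethylsilyl)oxy]-3-[(trimethylsilyl)oxy]non-4-enoyl]-1,3-oxazolidin-2-one | C[C@H](O[Si](CC)(CC)CC)[C@H](O[Si](C)(C)C(C)(C)C)[C@@H](C)/C=C(\C)[C@@H](O[Si](C)(C)C)[C@@H](C)C(=O)N1[C@@H](Cc2ccccc2)COC1=O | intermediate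
11 | (S)-4-benzyl-3-[(2R,3S,4E,6S,7R,8S)-7-[(tert-butyldimethylsilyl)oxy]-3,8-dihydroxy-2,4,6-trimethylnon-4-enoyl]-1,3-oxazolidin-2-one | C[C@H](O)[C@H](O[Si](C)(C)C(C)(C)C)[C@@H](C)/C=C(\C)[C@@H](O)[C@@H](C)C(=O)N1[C@@H](Cc2ccccc2)COC1=O | intermediate
12 | (S)-4-benzyl-3-[(2R,3S,4S,5S,6S,7R,8S)-7-[(tert-butyldimethylsilyl)oxy]-4,5-epoxy-3,8-dihydroxy-2,4,6-trimethylnonanoyl]-1,3-oxazolidin-2-one | C[C@H](O)[C@H](O[Si](C)(C)C(C)(C)C)[C@@H](C)[C@@H]1O[C@@]1(C)[C@@H](O)[C@@H](C)C(=O)N1[C@@H](Cc2ccccc2)COC1=O | intermediate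
13 | (S)-4-benzyl-3-[(2R,3S)-3-[(2S,3S,4S,5R,6S)-5-[(tert-butyldimethylsilyl)oxy]-3-hydroxy-2,4,6-trimethyloxan-2-yl]-3-hydroxy-2-methylpropanoyl]-1,3-oxazolidin-2-one | C[C@H](O1)[C@H](O[Si](C)(C)C(C)(C)C)[C@@H](C)[C@H](O)[C@@]1(C)[C@@H](O)[C@@H](C)C(=O)N1[C@@H](Cc2ccccc2)COC1=O | intermediate
14 | (3R,4S,4aR,6S,7R,8S,8aS)-7-[(tert-butyldimethylsilyl)oxy]-4-hydroxy-3,4a,6,8-tetramethylhexahydropyrano[3,2-b]pyran-2(3H)-one | CC(C)(C)[Si](C)(C)O[C@@H]1[C@@H](C)[C@@H]2OC(=O)[C@H](C)[C@H](O)[C@@]2(C)O[C@H]1C | intermediate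
15 | (3R,4S,4aS,6S,7R,8S,8aS)-7-[(tert-butyldimethylsilyl)oxy]-3,4a,6,8-tetramethyl-2-oxooctahydropyrano[3,2-b]pyran-4-yl acetate | CC(C)(C)[Si](C)(C)O[C@@H]1[C@@H](C)[C@@H]2OC(=O)[C@H](C)[C@H](OC(C)=O)[C@@]2(C)O[C@H]1C | intermediate
16 | (3R,4S,4aS,6S,7R,8R,8aS)-7-hydroxy-3,4a,6,8-tetramethyl-2-oxooctahydropyrano[3,2-b]pyran-4-yl acetate | O[C@@H]1[C@@H](C)[C@@H]2OC(=O)[C@H](C)[C@H](OC(C)=O)[C@@]2(C)O[C@H]1C | intermediate
17 | (diphenoxyphosphoryl)acetic acid | OC(=O)CP(=O)(Oc1ccccc1)Oc1ccccc1 | starting material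
18 | (3R,4S,4aS,6S,7R,8R,8aS)-4-acetoxy-3,4a,6,8-tetramethyl-2-oxooctahydropyrano[3,2-b]pyran-7-yl (diphenoxyphosphoryl)acetate | O=C(CP(=O)(Oc1ccccc1)Oc1ccccc1)O[C@@H]1[C@@H](C)[C@@H]2OC(=O)[C@H](C)[C@H](OC(C)=O)[C@@]2(C)O[C@H]1C | intermediate
19 | octane-1,2-diol (racemic) | CCCCCCC(O)CO | starting material
20 | 2-oxooctanal | CCCCCCC(=O)C=O | intermediate
21 | botcinin J | CCCCCCC(=O)/C=C\C(=O)O[C@@H]1[C@@H](C)[C@@H]2OC(=O)[C@H](C)[C@H](OC(C)=O)[C@@]2(C)O[C@H]1C | target

## Step count and risks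

Total step count: 13. Longest linear sequence: 12 steps (steps 1–11 and 13, from ethyl (S)-lactate); step 12 makes the aldehyde partner.

The three steps most likely to fail:

Step 8 (the proposed new step). The uncatalysed preference of such hydroxy epoxides is 5-exo attack at C5, which would give a tetrahydrofuran, and an acid can also trigger a semipinacol shift at C4. If catalyst control does not override this, the known-chemistry fallback sets out from enal 8 and comes back to the route at lactone 14. Wittig methylenation of 8 (Ph3P=CH2, THF) gives the diene tert-butyl{[(2S,3R,4S,5E)-4,6-dimethyl-2-[(triethylsilyl)oxy]octa-5,7-dien-3-yl]oxy}dimethylsilane F1. PPTS in methanol removes the triethylsilyl group to give the dienol (2S,3R,4S,5E)-3-[(tert-butyldimethylsilyl)oxy]-4,6-dimethylocta-5,7-dien-2-ol F2. Shi epoxidation with the enantiomer of the fructose-derived ketone (KHSO5 as 2KHSO5·KHSO4·K2SO4, K2CO3 buffer) takes the trisubstituted alkene and gives the vinyl epoxide (2S,3R,4S)-3-[(tert-butyldimethylsilyl)oxy]-4-[(2S,3S)-3-ethenyl-3-methyloxiran-2-yl]pentan-2-ol F3. Camphorsulfonic acid in CH2Cl2 then closes the pyran by the well-established vinyl-directed 6-endo opening at the allylic, fully substituted carbon, giving (2R,3S,4S,5R,6S)-5-[(tert-butyldimethylsilyl)oxy]-2-ethenyl-2,4,6-trimethyloxan-3-ol F4. Ozonolysis (O3, then PPh3) gives the non-enolisable aldehyde (2S,3S,4S,5R,6S)-5-[(tert-butyldimethylsilyl)oxy]-3-hydroxy-2,4,6-trimethyloxane-2-carbaldehyde F5. The MgCl2-catalysed anti-aldol of imide 9 with F5 (Me3SiCl, Et3N), reinforced by chelation of magnesium between the aldehyde and the ring oxygen, gives the bis(trimethylsilyl) ether of 13 F6, which PPTS in methanol converts into 13, and Et3N lactonises 13 to 14.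

Step 5. The terminal alkene of 6 is allylically branched and flanked by two bulky silyl ethers, so the metathesis may stall or dimerise. The fallback sets out from 6 and comes back at enal 8: ozonolysis of 6 (O3, CH2Cl2, −78 °C; PPh3) gives the aldehyde (2R,3R,4S)-3-[(tert-butyldimethylsilyl)oxy]-2-methyl-4-[(triethylsilyl)oxy]pentanal F7, and Wittig olefination with the stabilised ylide 2-(triphenylphosphoranylidene)propanal (toluene, 80 °C) gives the E-enal 8.

Step 13. The Z/E ratio with an α-keto aldehyde is untested, and the Z-keto enoate can isomerise. The fallback sets out from alcohol 16 and comes back at the target 21 by an alkyne route. Esterification of 16 with propiolic acid (DCC, catalytic DMAP, −20 °C) gives the propiolate (3R,4S,4aS,6S,7R,8R,8aS)-4-acetoxy-3,4a,6,8-tetramethyl-2-oxooctahydropyrano[3,2-b]pyran-7-yl prop-2-ynoate F8. Deprotonation of the alkyne C–H with LiN(SiMe3)2 at −78 °C and addition to heptanal gives the 4-hydroxydec-2-ynoate ester F9 (both epimers at the new carbinol). Dess–Martin periodinane gives the 4-oxodec-2-ynoate ester F10. Semi-hydrogenation (H2, Pd/CaCO3 poisoned with Pb(OAc)2, quinoline, EtOAc) gives the Z-enoate 21.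

## Further compounds

F1 | step 8 | tert-butyl{[(2S,3R,4S,5E)-4,6-dimethyl-2-[(triethylsilyl)oxy]octa-5,7-dien-3-yl]oxy}dimethylsilane | C[C@H](O[Si](CC)(CC)CC)[C@H](O[Si](C)(C)C(C)(C)C)[C@@H](C)/C=C(\C)C=C
F2 | step 8 | (2S,3R,4S,5E)-3-[(tert-butyldimethylsilyl)oxy]-4,6-dimethylocta-5,7-dien-2-ol | C[C@H](O)[C@H](O[Si](C)(C)C(C)(C)C)[C@@H](C)/C=C(\C)C=C
F3 | step 8 | (2S,3R,4S)-3-[(tert-butyldimethylsilyl)oxy]-4-[(2S,3S)-3-ethenyl-3-methyloxiran-2-yl]pentan-2-ol | C[C@H](O)[C@H](O[Si](C)(C)C(C)(C)C)[C@@H](C)[C@@H]1O[C@@]1(C)C=C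
F4 | step 8 | (2R,3S,4S,5R,6S)-5-[(tert-butyldimethylsilyl)oxy]-2-ethenyl-2,4,6-trimethyloxan-3-ol | C[C@H](O1)[C@H](O[Si](C)(C)C(C)(C)C)[C@@H](C)[C@H](O)[C@@]1(C)C=C
F5 | step 8 | (2S,3S,4S,5R,6S)-5-[(tert-butyldimethylsilyl)oxy]-3-hydroxy-2,4,6-trimethyloxane-2-carbaldehyde | C[C@H](O1)[C@H](O[Si](C)(C)C(C)(C)C)[C@@H](C)[C@H](O)[C@@]1(C)C=O
F6 | step 8 | bis(trimethylsilyl) ether of 13 (both hydroxyls silylated) | C[C@H](O1)[C@H](O[Si](C)(C)C(C)(C)C)[C@@H](C)[C@H](O[Si](C)(C)C)[C@@]1(C)[C@@H](O[Si](C)(C)C)[C@@H](C)C(=O)N1[C@@H](Cc2ccccc2)COC1=O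
F7 | step 5 | (2R,3R,4S)-3-[(tert-butyldimethylsilyl)oxy]-2-methyl-4-[(triethylsilyl)oxy]pentanal | C[C@H](O[Si](CC)(CC)CC)[C@H](O[Si](C)(C)C(C)(C)C)[C@@H](C)C=O
F8 | step 13 | (3R,4S,4aS,6S,7R,8R,8aS)-4-acetoxy-3,4a,6,8-tetramethyl-2-oxooctahydropyrano[3,2-b]pyran-7-yl prop-2-ynoate | C#CC(=O)O[C@@H]1[C@@H](C)[C@@H]2OC(=O)[C@H](C)[C@H](OC(C)=O)[C@@]2(C)O[C@H]1C
F9 | step 13 | (3R,4S,4aS,6S,7R,8R,8aS)-4-acetoxy-3,4a,6,8-tetramethyl-2-oxooctahydropyrano[3,2-b]pyran-7-yl 4-hydroxydec-2-ynoate (both epimers at the side-chain carbinol) | CCCCCCC(O)C#CC(=O)O[C@@H]1[C@@H](C)[C@@H]2OC(=O)[C@H](C)[C@H](OC(C)=O)[C@@]2(C)O[C@H]1C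
F10 | step 13 | (3R,4S,4aS,6S,7R,8R,8aS)-4-acetoxy-3,4a,6,8-tetramethyl-2-oxooctahydropyrano[3,2-b]pyran-7-yl 4-oxodec-2-ynoate | CCCCCCC(=O)C#CC(=O)O[C@@H]1[C@@H](C)[C@@H]2OC(=O)[C@H](C)[C@H](OC(C)=O)[C@@]2(C)O[C@H]1C
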